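**Retrosynthetic overview**

1. Veramycin A (14) ⇐ bromopyrone 12 + alkenylboronate 13: the (E)-hydroxypropenyl arm is attached last by sp2–sp2 coupling at the aryl bromide.
2. 12 ⇐ open triketide 11: the 2-pyrone, the only ring made that survives, is closed at its lactone C–O bond (O1–C2) by enol-lactonisation. This is the key bond.
3. 11 ⇐ cis-β-lactone 8 + acetoacetate dianion 10 (C5–C6): the β-lactone acts as acyl donor and its ring oxygen is released as the free C3'–OH, so no protecting group is needed.
4. 8 ⇐ (S)-aldehyde 5 + methylketene (asymmetric [2+2], sets C2' and C3'); 5 ⇐ styrene 4 ⇐ aldehyde 1 (asymmetric hydroformylation, sets C4').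
5. Ring order: β-lactone (step 3, relay ring) → 2-pyrone (step 4); the arene is bought.

Side-chain numbering: C2' is attached to the pyrone, C3' bears OH, C4' is benzylic. Target configuration is 2'S,3'R,4'S, i.e. all-syn Me/OH/Me in the zigzag.

Assumption: the catalyst antipodes named in steps 2 and 3 and in the fallback reduction are those expected by analogy with simpler substrates; if the sense is opposite here, the mirror-image (or pseudo-enantiomeric) catalyst is used with nothing else changed.

**Route**

Step 1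
Reactants: 1 2-bromo-4-methylbenzaldehyde; 2 methyltriphenylphosphonium bromide
Product: 4 2-bromo-1-ethenyl-4-methylbenzene, via methylenetriphenylphosphorane 3 (not isolated)
Conditions: KOtBu (1.2 equiv), THF, 0 °C → rt
Reagents that add atoms: none
Why: Wittig methylenation of an aryl aldehyde with a non-stabilised ylide gives the terminal styrene; no stereocentre is formed and the ArBr is inert.

Step 2
Reactants: 4 2-bromo-1-ethenyl-4-methylbenzene
Product: 5 (2S)-2-(2-bromo-4-methylphenyl)propanal
Conditions: Rh(acac)(CO)2 (0.5 mol %), (S,R)-BINAPHOS (2 mol %), CO/H2 1:1 (50 bar), PhMe, 50 °C; short silica plug, used at once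
Reagents that add atoms: carbon monoxide, [C-]#[O+]
Why: Rh-catalysed asymmetric hydroformylation of a vinylarene is branched-selective through the benzylic Rh–alkyl, and the chiral phosphine–phosphite ligand sets C4' as S; neutral conditions spare the ArBr and the labile α-aryl aldehyde.

Step 3
Reactants: 5 (2S)-2-(2-bromo-4-methylphenyl)propanal; 6 propanoyl chloride
Product: 8 (3S,4R)-4-[(1S)-1-(2-bromo-4-methylphenyl)ethyl]-3-methyloxetan-2-one, via methylketene 7 (not isolated)
Conditions: O-TMS-quinidine (15 mol %), LiI (3 equiv), iPr2NEt (2.5 equiv), 6 (2 equiv, slow addition), CH2Cl2/Et2O 10:1, −78 °C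
Reagents that add atoms: none
Why: Cinchona alkaloid/Lewis acid-catalysed acyl halide–aldehyde cyclocondensation (formal ketene–aldehyde [2+2]: ammonium-enolate aldol, then lactonisation). The (Z)-ammonium enolate adds through a Li-templated chair to give the cis-lactone with C3 S and C4 R (= C2' S, C3' R) under catalyst control. This is also the Felkin sense for the (S)-aldehyde, and the minor diastereomer from residual (R)-5 is removed here.

Step 4
Reactants: 8 (3S,4R)-4-[(1S)-1-(2-bromo-4-methylphenyl)ethyl]-3-methyloxetan-2-one; 9 ethyl 2-ethyl-3-oxobutanoate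
Product: 12 6-[(2S,3R,4S)-4-(2-bromo-4-methylphenyl)-3-hydroxypentan-2-yl]-3-ethyl-4-hydroxy-2H-pyran-2-one, via ketoester dianion 10 (not isolated), via open-chain triketide ester 11 (not isolated)
Conditions: 9 (3 equiv), LDA (2.0 equiv per 9), THF, 0 °C; add 8, −78 → −40 °C; AcOH, −78 °C → rt; then DBU (5 equiv), PhMe added, 60 °C; 1 M HCl work-up
Reagents that add atoms: none
Why: Proposed new method: a β-lactone-to-2-pyrone relay in which the strained acyl–O bond of 8 (about 23 kcal/mol) acylates the hard, unhindered γ-carbanion of dianion 10 at C=O (SN2 at C4 is blocked by the α-branched substituent), the tetrahedral intermediate can only collapse by expelling the substrate's own C3' alkoxide, and the resulting 3,5-dione is at once deprotonated at C5 by a second equivalent of dianion, which stops over-addition, retro-aldol and C2' epimerisation; after AcOH, DBU generates the dione enolate whose C6 oxygen attacks the ethyl ester (6-membered acyl substitution, loss of EtOH) and the aromatic pyronate is the thermodynamic sink, so the lactone C–O bond made in step 3 is traded for the pyrone O1–C2 bond with no stereocentre formed or touched; closest known reactions are acyl-carbon opening of β-lactones by enolates and amines, dianion acylation by Weinreb amides or esters, and DBU-mediated lactonisation of 3,5-diketoesters to 4-hydroxy-2-pyrones.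

Step 5
Reactants: 12 6-[(2S,3R,4S)-4-(2-bromo-4-methylphenyl)-3-hydroxypentan-2-yl]-3-ethyl-4-hydroxy-2H-pyran-2-one; 13 (2E)-3-(4,4,5,5-tetramethyl-1,3,2-dioxaborolan-2-yl)prop-2-en-1-ol
Product: 14 Veramycin A, 3-ethyl-4-hydroxy-6-[(2S,3R,4S)-3-hydroxy-4-{2-[(1E)-3-hydroxyprop-1-en-1-yl]-4-methylphenyl}pentan-2-yl]-2H-pyran-2-one
Conditions: SPhos Pd G3 (3 mol %), K3PO4 (4 equiv), 13 (1.5 equiv), THF/H2O 4:1, 60 °C; work-up at pH 4
Reagents that add atoms: none
Why: Suzuki–Miyaura coupling of an ortho-substituted aryl bromide with an (E)-alkenylboronate proceeds with retention of alkene geometry; in aqueous phosphate the pyrone is a spectator pyronate, the free alcohols are tolerated and no stereocentre is affected.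

**Compound list**

1 | 2-bromo-4-methylbenzaldehyde | O=Cc1ccc(C)cc1Br | starting material
2 | methyltriphenylphosphonium bromide | C[P+](c1ccccc1)(c1ccccc1)c1ccccc1.[Br-] | starting material
3 | methylenetriphenylphosphorane | C=P(c1ccccc1)(c1ccccc1)c1ccccc1 | intermediate (not isolated)
4 | 2-bromo-1-ethenyl-4-methylbenzene | C=Cc1ccc(C)cc1Br | intermediate
5 | (2S)-2-(2-bromo-4-methylphenyl)propanal | O=C[C@@H](C)c1ccc(C)cc1Br | intermediate
6 | propanoyl chloride | CCC(=O)Cl | starting material
7 | methylketene (prop-1-en-1-one) | CC=C=O | intermediate (not isolated)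
8 | (3S,4R)-4-[(1S)-1-(2-bromo-4-methylphenyl)ethyl]-3-methyloxetan-2-one (cis-β-lactone) | O=C1[C@@H](C)[C@H](O1)[C@@H](C)c2ccc(C)cc2Br | intermediate
9 | ethyl 2-ethyl-3-oxobutanoate (racemic) | CCOC(=O)C(CC)C(C)=O | starting material
10 | dilithium dianion of ethyl 2-ethyl-3-oxobutanoate | [Li+].[Li+].[CH2-]C(=O)[C-](CC)C(=O)OCC | intermediate (not isolated)
11 | ethyl (6S,7R,8S)-8-(2-bromo-4-methylphenyl)-2-ethyl-7-hydroxy-6-methyl-3,5-dioxononanoate (C2 epimers, enol tautomers) | CCOC(=O)C(CC)C(=O)CC(=O)[C@@H](C)[C@H](O)[C@@H](C)c1ccc(C)cc1Br | intermediate (not isolated)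
12 | 6-[(2S,3R,4S)-4-(2-bromo-4-methylphenyl)-3-hydroxypentan-2-yl]-3-ethyl-4-hydroxy-2H-pyran-2-one | CCc1c(O)cc([C@@H](C)[C@H](O)[C@@H](C)c2ccc(C)cc2Br)oc1=O | intermediate
13 | (2E)-3-(4,4,5,5-tetramethyl-1,3,2-dioxaborolan-2-yl)prop-2-en-1-ol | OC/C=C/B1OC(C)(C)C(C)(C)O1 | starting material
14 | Veramycin A | CCc1c(O)cc([C@@H](C)[C@H](O)[C@@H](C)c2ccc(C)cc2/C=C/CO)oc1=O | target

**Step count**

Total steps: 5. Longest linear sequence: 5 (1 → 4 → 5 → 8 → 12 → 14). No protecting groups or auxiliaries.

**Three steps most likely to fail, with fallbacks**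

Step 4 (the proposed new step). The dianion may act as a base toward the α-H of 8, causing C2' epimerisation or β-elimination. The DBU stage could also dehydrate the β-hydroxy ketone or epimerise C2'. The fallback sets out from 8 and uses only known chemistry. The lactone is opened with MeONHMe·HCl/Me2AlCl to the Weinreb amide (2S,3R,4S)-4-(2-bromo-4-methylphenyl)-3-hydroxy-N-methoxy-N,2-dimethylpentanamide F5. The alcohol is silylated (TESOTf, 2,6-lutidine) to the triethylsilyl ether of that amide F6. Dianion 10 then acylates F6 at −78 → 0 °C to give the silyl-protected triketide ester F7, which DBU in toluene lactonises to the silyl-protected bromopyrone F8. HF·pyridine removes the silyl group, and the fallback comes back to the route at 12.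

Step 3. The α-aryl aldehyde may racemise or be O-acylated to its enol ester under amine/acyl chloride conditions, and the branched aldehyde may react slowly. The fallback sets out from 5 and replaces the catalytic [2+2] by an auxiliary-controlled boron aldol. (S)-4-Benzyl-3-propanoyl-oxazolidin-2-one, Bu2BOTf and iPr2NEt in CH2Cl2 at −78 °C give the Evans syn adduct (4S)-4-benzyl-3-[(2S,3R,4S)-4-(2-bromo-4-methylphenyl)-3-hydroxy-2-methylpentanoyl]-1,3-oxazolidin-2-one F3. LiOH/H2O2 cleaves the auxiliary to (2S,3R,4S)-4-(2-bromo-4-methylphenyl)-3-hydroxy-2-methylpentanoic acid F4. Carboxyl-activating lactonisation (PhSO2Cl, pyridine, 0 °C, retention at C3') comes back to the route at 8.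

Step 2. The ortho-bromo substituent may lower the ee or branched selectivity, and 5 is configurationally fragile. The fallback sets out from 4 and moves the enantio-determining event to a dynamic kinetic resolution. Hydroformylation without a chiral ligand (Rh(acac)(CO)2/PPh3, CO/H2) gives racemic 2-(2-bromo-4-methylphenyl)propanal F1. Ru-diphosphine/diamine hydrogenation under base (RuCl2[(S)-SDP][(R,R)-DACH], KOtBu, iPrOH, H2), in which the aldehyde racemises faster than it is reduced, gives the storable (2S)-2-(2-bromo-4-methylphenyl)propan-1-ol F2. Buffered Dess–Martin oxidation (NaHCO3, CH2Cl2, 0 °C) comes back to the route at 5 just before step 3.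

**Further compounds**

F1 | step 2 | racemic 2-(2-bromo-4-methylphenyl)propanal | O=CC(C)c1ccc(C)cc1Br
F2 | step 2 | (2S)-2-(2-bromo-4-methylphenyl)propan-1-ol | OC[C@@H](C)c1ccc(C)cc1Br
F3 | step 3 | (4S)-4-benzyl-3-[(2S,3R,4S)-4-(2-bromo-4-methylphenyl)-3-hydroxy-2-methylpentanoyl]-1,3-oxazolidin-2-one | O=C1OC[C@H](Cc2ccccc2)N1C(=O)[C@@H](C)[C@H](O)[C@@H](C)c3ccc(C)cc3Br
F4 | step 3 | (2S,3R,4S)-4-(2-bromo-4-methylphenyl)-3-hydroxy-2-methylpentanoic acid | OC(=O)[C@@H](C)[C@H](O)[C@@H](C)c1ccc(C)cc1Br
F5 | step 4 | (2S,3R,4S)-4-(2-bromo-4-methylphenyl)-3-hydroxy-N-methoxy-N,2-dimethylpentanamide | CON(C)C(=O)[C@@H](C)[C@H](O)[C@@H](C)c1ccc(C)cc1Br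
F6 | step 4 | (2S,3R,4S)-4-(2-bromo-4-methylphenyl)-N-methoxy-N,2-dimethyl-3-[(triethylsilyl)oxy]pentanamide | CON(C)C(=O)[C@@H](C)[C@H](O[Si](CC)(CC)CC)[C@@H](C)c1ccc(C)cc1Br
F7 | step 4 | ethyl (6S,7R,8S)-8-(2-bromo-4-methylphenyl)-2-ethyl-6-methyl-3,5-dioxo-7-[(triethylsilyl)oxy]nonanoate | CCOC(=O)C(CC)C(=O)CC(=O)[C@@H](C)[C@H](O[Si](CC)(CC)CC)[C@@H](C)c1ccc(C)cc1Br
F8 | step 4 | 6-[(2S,3R,4S)-4-(2-bromo-4-methylphenyl)-3-[(triethylsilyl)oxy]pentan-2-yl]-3-ethyl-4-hydroxy-2H-pyran-2-one | CCc1c(O)cc([C@@H](C)[C@H](O[Si](CC)(CC)CC)[C@@H](C)c2ccc(C)cc2Br)oc1=O
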